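The partner is the reagent to follow in these flasks: it joins the starting material, and it also decays.

    starting material + partner ⇌ target (K1 = 67 M⁻¹, k1 = 45 M⁻¹ h⁻¹, Ea1 = 47.0 kJ mol⁻¹, ΔH1 = −34.0 kJ mol⁻¹)
    second substrate + partner ⇌ second product (K2 = 290 M⁻¹, k2 = 4.7 M⁻¹ h⁻¹, Ea2 = 69.0 kJ mol⁻¹, ΔH2 = −10.0 kJ mol⁻¹)
    partner → decomposed reagent (k3 = 0.024 h⁻¹, Ea3 = 115 kJ mol⁻¹)
    (constants at 40 °C)

| flask | starting material | partner | second substrate | temperature | time | remark |
|---|---|---|---|---|---|---|
| eta | 0.020 M | 1.00 equiv | 0.200 equiv (in portions, 2, over 4.0 d) | 40 °C | 10 d | first portion at the start, last at 4.0 d |
| theta | 0.020 M | 1.00 equiv | 0.200 equiv (fed, over 4.0 d) |  | 10 d | the addition at 10 °C, then warmed to 40 °C; the feed brings no volume worth counting |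
| beta | 0.020 M (fed, over 4.0 d) | 1.00 equiv | 0.200 equiv | 40 °C | 10 d | all else is in the flask from the start; the feed brings no volume worth counting |
| gamma | 0.020 M | 1.00 equiv | 0.200 equiv (fed, over 4.0 d) | 40 °C | 10 d | all else is in the flask from the start; the feed brings no volume worth counting |
| alpha | 0.020 M (fed, over 25 h) | 1.00 equiv | 0.200 equiv | 40 °C | 10 d | all else is in the flask from the start; the feed brings no volume worth counting |

- the constants hold at 40 °C; other temperatures follow from the activation energies and enthalpies

* the flask that comes out highest in amount of target, in percent of the starting material charged, or "all alike" when all lie within 1.5 percentage points (eta / theta / beta / gamma / alpha / all alike)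
* target at the end, in percent of the starting material charged, eta
* target at the end, in percent of the starting material charged, theta
* target at the end, in percent of the starting material charged, beta
* target at the end, in percent of the starting material charged, gamma
* target at the end, in percent of the starting material charged, alpha

Step one comes to balance in about 1.11 h, far quicker than the partner's bare decay time of 41.7 h, so at 40 °C target follows the partner. With equal charges, the equilibrium constant times the charge is 1.34, and the quadratic gives a target share of 43.2%.

That share does not last: the partner has a decay path of its own, step three, and the starting material has none, so the partner is the limiting reagent. So I write its balance. Leaving the second substrate aside for the moment, partner counted free and in target falls through the decay of its free part, and once target has faded, the free share is 42.7%. This gives the pool lifetime 4.06 d, the time in which free and target-bound partner together fall by a factor e at 40 °C, with the starting material near its charge. Target is then the first share times the exponential of minus the time at 40 °C over the pool lifetime, which makes 3.69% for a flask warm throughout.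

One objection is that the free share starts at 56.8%, higher than the late value, so the early fall is steeper. Integrating the balance exactly adds two corrections of opposite sign, 0.579 and 0.566, which nearly cancel, so the estimate stands.

A second objection is the second substrate, which can hold up to 0.200 equiv of partner away from decay and returns it in about 2.57 d, shorter than the pool lifetime. I therefore take my figure as the low side for the warm flasks. In beta the feed outlasts the bare decay time, so I place beta lowest of those.

Theta spends its feed at 10 °C, where the decay constant is 2.23 × 10⁻⁴ h⁻¹. Even wholly free partner would lose about 2.14% there, so theta's clock starts at the warming, and I commit to 9.87%, above the warm flasks.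

The forecast also names theta, on the ground that “the final yield is set by how much partner survives decomposition”. It gives theta 10.5%, eta 5.4%, beta 3.9%, gamma 5.2% and alpha 4.8%, so it stands above my figure in each flask.

The simulation gives theta 10.1%, the highest, against eta 4.22%, beta 3.84%, gamma 4.21% and alpha 4.53%. At the warming, after 4.00 d, theta held 1.65 × 10⁻⁴ M of decomposed reagent, out of 0.0200 M of partner charged. Its cold days are 0.985 pool lifetimes spared, a factor of 2.68, while the reading of theta over eta is 2.39.

Theta read at the end of its feed, at 4.0 d, has spent no time at 40 °C, so the exponential factor is 1.00. Target should then stand at the equal-charge share for 10 °C, where the constant times the charge is 5.35, which gives 65.1%. The computed flask holds 64.2%.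

The numbers stand for no real mixture; the run is a simulation.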